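**Plan**
- Retrosynthetic cuts, in order: the silyl ether on ring C; the (Z)-enal, taken back through a (Z)-allylic alcohol to an alkyne that is cut off at C5 of ring A; the O–C9 bond of the 4-hydroxybenzoate; O1–C2 together with C3–C9; finally C3–C3a.
- Enabling feature: in ring B the bond O1–C2 and the exocyclic bond C3–C9 start from neighbouring carbons. Erasing both leaves C2=C3 as an alkene tying ring C to the carbon ortho to the ring A phenol (a 2-hydroxystilbene), and leaves C9 as carbon monoxide.
- Forward: rings A and C are bought (4-bromoguaiacol, vanillin) and joined by a Heck reaction. Ring B, the only ring made, closes in the oxypalladation–methoxycarbonylation. Ester reduction, Mitsunobu acylation and a Sonogashira/semihydrogenation/MnO2 sequence at C5 follow.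
- Stereochemistry: C2 comes from the alkene face chosen by the chiral bisoxazoline–palladium complex. C3 follows stereospecifically (E alkene, anti addition, retentive CO insertion, hence 2,3-trans). The Z alkene comes from syn semihydrogenation.
- The C5 bromine is a spectator that deactivates the phenol less than a carbonyl group would, and the labile (Z)-enal appears only in the penultimate step.

Key step: step 5

Labels: dihydrobenzofuran numbering O1, C2, C3, C3a, C4–C7, C7a. C9 is the exocyclic carbon on C3. Ring A is the benzo ring, ring B the dihydrofuran ring, ring C the aryl group on C2.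

Assumption: the sense of induction of the bisoxazoline in the new cyclisation cannot be derived from precedent; its two antipodes are equally available, and whichever delivers the drawn enantiomer is to be used.

**Step 1**
Reactants: 1 4-bromo-2-methoxyphenol
Product: 2 4-bromo-2-iodo-6-methoxyphenol
Conditions: I2, KI, NaOH, H2O–MeOH, 0 °C to rt
Reagents that add atoms: iodine, [I][I]
Why: Electrophilic aromatic iodination of the phenoxide, whose oxygen overrides the methoxy and bromo directors and whose para position (Br) and one ortho position (OMe) are blocked, so iodine can enter only at C6.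

**Step 2**
Reactants: 3 vanillin
Product: 4 3-methoxy-4-(triisopropylsilyloxy)benzaldehyde
Conditions: TIPSCl, imidazole, DMF, rt
Reagents that add atoms: triisopropylsilyl chloride, CC(C)[Si](Cl)(C(C)C)C(C)C
Why: Imidazole-promoted O-silylation of a phenol, with the bulky triisopropylsilyl group chosen because it must outlast ylide, hot amine, traces of CF3CO2H, aluminium hydride and MnO2.

**Step 3**
Reactants: 4 3-methoxy-4-(triisopropylsilyloxy)benzaldehyde
Product: 5 triisopropyl(2-methoxy-4-vinylphenoxy)silane
Conditions: Ph3PCH3Br, KOt-Bu, THF, 0 °C to rt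
Reagents that add atoms: methyltriphenylphosphonium bromide, C[P+](c1ccccc1)(c1ccccc1)c1ccccc1.[Br-]
Why: Wittig methylenation of an aromatic aldehyde with the preformed non-stabilised ylide, so that no free alkoxide meets the aryl silyl ether.

**Step 4**
Reactants: 2 4-bromo-2-iodo-6-methoxyphenol; 5 triisopropyl(2-methoxy-4-vinylphenoxy)silane
Product: 6 4-bromo-2-methoxy-6-[(E)-2-(3-methoxy-4-triisopropylsilyloxyphenyl)ethenyl]phenol
Conditions: Pd(OAc)2 (3 mol %), P(o-tol)3, Et3N, MeCN, 80 °C
Reagents that add atoms: none
Why: Mizoroki–Heck arylation, in which zerovalent palladium inserts into the C–I bond far faster than into the C–Br bond, the aryl group adds to the unsubstituted styrene terminus (C3–C3a bond), and syn β-hydride elimination gives the E stilbene.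

**Step 5**
Reactants: 6 4-bromo-2-methoxy-6-[(E)-2-(3-methoxy-4-triisopropylsilyloxyphenyl)ethenyl]phenol; 7 carbon monoxide; 8 methanol
Product: 9 methyl (2S,3S)-5-bromo-7-methoxy-2-(3-methoxy-4-triisopropylsilyloxyphenyl)-2,3-dihydrobenzofuran-3-carboxylate (2,3-trans)
Conditions: Pd(OCOCF3)2 (10 mol %), 2,2'-(propane-2,2-diyl)bis(4-phenyl-4,5-dihydrooxazole) (12 mol %, one enantiomer, chosen to give the 2S,3S ester), p-benzoquinone (2 equiv), CO (10 bar), MeOH–CH2Cl2 1:1, 0 °C to rt
Reagents that add atoms: carbon monoxide (7), [C-]#[O+]; methanol (8), CO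
Why: Proposed new method: the cationic palladium trifluoroacetate–bisoxazoline complex binds one face of the C2=C3 bond of 6, the ring A phenol oxygen (ring A twisted out of the alkene plane) attacks C2 from the opposite face, the C3–palladium σ-benzyl bond so formed inserts CO with retention, methanol cleaves the acyl complex to the ester, and benzoquinone with the released CF3CO2H takes zerovalent palladium back to the divalent state. The closest known reaction types are the alkoxypalladation–methoxycarbonylation of hydroxyalkenes (exo closures), the 5-endo-dig cyclisation–methoxycarbonylation of 2-alkynylphenols to benzofuran-3-carboxylates, the enantioselective Wacker-type cyclisation of 2-allylphenols and the oxidative cyclisation of 2-hydroxystilbenes to 2-arylbenzofurans with divalent palladium, and what is new is the interception of the alkene-derived endo intermediate by CO under ligand control. Ring B closes in the 5-endo-trig mode, which is workable only as an outside (anti) attack on the metal-bound alkene, as in 5-endo iodoetherification, because a syn insertion into a Pd–O bond would need O1, C2, C3 and Pd coplanar inside the forming five-membered ring. C2 is set by the alkene face that the twofold-symmetric ligand leaves open to oxygen, and C3 follows from it stereospecifically, since anti addition to the E alkene puts palladium, and after the retentive insertion C9, trans to ring C, which gives the (2S,3S) ester without any epimerisation. Regioselectivity is built into the substrate, as only attack at C2 closes a ring and C2 is the carbon whose developing positive charge the para-silyloxy group of ring C stabilises. The selectivity that has to be won is CO capture ahead of loss of the C2 hydrogen, the only β-hydrogen and cis to palladium, and it is favoured by CO pressure, by the chelating ligand that leaves no free cis site once CO is bound, by low temperature and by η3-benzyl stabilisation through ring A, while the C5–Br bond is inert to phosphine-free palladium at this temperature.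

**Step 6**
Reactants: 9 methyl (2S,3S)-5-bromo-7-methoxy-2-(3-methoxy-4-triisopropylsilyloxyphenyl)-2,3-dihydrobenzofuran-3-carboxylate
Product: 10 [(2S,3R)-5-bromo-7-methoxy-2-(3-methoxy-4-triisopropylsilyloxyphenyl)-2,3-dihydrobenzofuran-3-yl]methanol
Conditions: i-Bu2AlH (3 equiv), CH2Cl2, −78 to 0 °C; aq. potassium sodium tartrate (KNaC4H4O6)
Reagents that add atoms: none
Why: Ester-to-alcohol reduction with a non-basic aluminium hydride that spares the aryl bromide and the silyl ether and avoids enolisation at C3, whose descriptor changes from S to R only because C9 drops in priority.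

**Step 7**
Reactants: 10 [(2S,3R)-5-bromo-7-methoxy-2-(3-methoxy-4-triisopropylsilyloxyphenyl)-2,3-dihydrobenzofuran-3-yl]methanol; 11 4-hydroxybenzoic acid
Product: 12 [(2S,3R)-5-bromo-7-methoxy-2-(3-methoxy-4-triisopropylsilyloxyphenyl)-2,3-dihydrobenzofuran-3-yl]methyl 4-hydroxybenzoate
Conditions: PPh3, DIAD, THF, 0 °C to rt
Reagents that add atoms: none
Why: Mitsunobu esterification, in which the carboxylic acid, far more acidic than the phenol of 11, is the partner that intercepts the C9 alkoxyphosphonium ion (a chemoselectivity established for unprotected phenolic acids), while C9 is not stereogenic and C3 is untouched.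

**Step 8**
Reactants: 12 [(2S,3R)-5-bromo-7-methoxy-2-(3-methoxy-4-triisopropylsilyloxyphenyl)-2,3-dihydrobenzofuran-3-yl]methyl 4-hydroxybenzoate; 13 prop-2-yn-1-ol
Product: 14 [(2S,3R)-5-(3-hydroxyprop-1-ynyl)-7-methoxy-2-(3-methoxy-4-triisopropylsilyloxyphenyl)-2,3-dihydrobenzofuran-3-yl]methyl 4-hydroxybenzoate
Conditions: Pd(PhCN)2Cl2 (3 mol %), [HP(t-Bu)3]BF4 (6 mol %), CuI (2 mol %), i-Pr2NH, 1,4-dioxane, rt
Reagents that add atoms: none
Why: Sonogashira coupling, in which the bulky electron-rich P(t-Bu)3 allows oxidative addition into the donor-substituted C5–Br bond at room temperature and the hindered amine spares the ester and the silyl ether.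

**Step 9**
Reactants: 14 [(2S,3R)-5-(3-hydroxyprop-1-ynyl)-7-methoxy-2-(3-methoxy-4-triisopropylsilyloxyphenyl)-2,3-dihydrobenzofuran-3-yl]methyl 4-hydroxybenzoate
Product: 15 [(2S,3R)-5-[(Z)-3-hydroxyprop-1-enyl]-7-methoxy-2-(3-methoxy-4-triisopropylsilyloxyphenyl)-2,3-dihydrobenzofuran-3-yl]methyl 4-hydroxybenzoate
Conditions: H2 (1 atm), Pd/CaCO3 poisoned with Pb(OAc)2, quinoline, EtOAc, rt, stopped after one equivalent of H2
Reagents that add atoms: none
Why: Lindlar semihydrogenation, which delivers both hydrogens to the same face of the surface-bound alkyne and so sets the Z geometry, while lead and quinoline poisoning stop the uptake at the alkene and spare the benzylic C2–O1 bond.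

**Step 10**
Reactants: 15 [(2S,3R)-5-[(Z)-3-hydroxyprop-1-enyl]-7-methoxy-2-(3-methoxy-4-triisopropylsilyloxyphenyl)-2,3-dihydrobenzofuran-3-yl]methyl 4-hydroxybenzoate
Product: 16 [(2S,3R)-7-methoxy-2-(3-methoxy-4-triisopropylsilyloxyphenyl)-5-[(Z)-3-oxoprop-1-enyl]-2,3-dihydrobenzofuran-3-yl]methyl 4-hydroxybenzoate
Conditions: activated MnO2 (15 equiv), CH2Cl2, 0 °C to rt, dark
Reagents that add atoms: none
Why: Heterogeneous MnO2 oxidation of the allylic alcohol, the only free aliphatic hydroxyl, under neutral conditions of the kind that carry Z-allylic alcohols to Z-enals with retention of geometry and leave the electron-poor benzoate phenol alone.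

**Step 11**
Reactants: 16 [(2S,3R)-7-methoxy-2-(3-methoxy-4-triisopropylsilyloxyphenyl)-5-[(Z)-3-oxoprop-1-enyl]-2,3-dihydrobenzofuran-3-yl]methyl 4-hydroxybenzoate
Product: 17 [(2S,3R)-2-(4-hydroxy-3-methoxyphenyl)-7-methoxy-5-[(Z)-3-oxoprop-1-enyl]-2,3-dihydrobenzofuran-3-yl]methyl 4-hydroxybenzoate (CNP0400980.1)
Conditions: n-Bu4NF, AcOH (1:1), THF, 0 °C, dark
Reagents that add atoms: none
Why: Fluoride-induced cleavage of the aryl silyl ether, buffered with acetic acid so that neither a free ring C phenoxide (which could open ring B through a para-quinone methide) nor a strong acid (which would turn the Z-enal into the E isomer) is present.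

**Compound list**
1 | 4-bromo-2-methoxyphenol | COc1cc(Br)ccc1O | starting material
2 | 4-bromo-2-iodo-6-methoxyphenol | COc1cc(Br)cc(I)c1O | intermediate
3 | vanillin (4-hydroxy-3-methoxybenzaldehyde) | COc1cc(C=O)ccc1O | starting material
4 | 3-methoxy-4-(triisopropylsilyloxy)benzaldehyde | COc1cc(C=O)ccc1O[Si](C(C)C)(C(C)C)C(C)C | intermediate
5 | triisopropyl(2-methoxy-4-vinylphenoxy)silane | COc1cc(C=C)ccc1O[Si](C(C)C)(C(C)C)C(C)C | intermediate
6 | 4-bromo-2-methoxy-6-[(E)-2-(3-methoxy-4-triisopropylsilyloxyphenyl)ethenyl]phenol | COc1cc(/C=C/c2cc(Br)cc(OC)c2O)ccc1O[Si](C(C)C)(C(C)C)C(C)C | intermediate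
7 | carbon monoxide | [C-]#[O+] | starting material
8 | methanol | CO | starting material
9 | methyl (2S,3S)-5-bromo-7-methoxy-2-(3-methoxy-4-triisopropylsilyloxyphenyl)-2,3-dihydrobenzofuran-3-carboxylate (trans) | COc1cc([C@H]2Oc3c(OC)cc(Br)cc3[C@@H]2C(=O)OC)ccc1O[Si](C(C)C)(C(C)C)C(C)C | intermediate
10 | [(2S,3R)-5-bromo-7-methoxy-2-(3-methoxy-4-triisopropylsilyloxyphenyl)-2,3-dihydrobenzofuran-3-yl]methanol | COc1cc([C@H]2Oc3c(OC)cc(Br)cc3[C@@H]2CO)ccc1O[Si](C(C)C)(C(C)C)C(C)C | intermediate
11 | 4-hydroxybenzoic acid | O=C(O)c1ccc(O)cc1 | starting material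
12 | [(2S,3R)-5-bromo-7-methoxy-2-(3-methoxy-4-triisopropylsilyloxyphenyl)-2,3-dihydrobenzofuran-3-yl]methyl 4-hydroxybenzoate | COc1cc([C@H]2Oc3c(OC)cc(Br)cc3[C@@H]2COC(=O)c2ccc(O)cc2)ccc1O[Si](C(C)C)(C(C)C)C(C)C | intermediate
13 | prop-2-yn-1-ol | C#CCO | starting material
14 | [(2S,3R)-5-(3-hydroxyprop-1-ynyl)-7-methoxy-2-(3-methoxy-4-triisopropylsilyloxyphenyl)-2,3-dihydrobenzofuran-3-yl]methyl 4-hydroxybenzoate | COc1cc([C@H]2Oc3c(OC)cc(C#CCO)cc3[C@@H]2COC(=O)c2ccc(O)cc2)ccc1O[Si](C(C)C)(C(C)C)C(C)C | intermediate
15 | [(2S,3R)-5-[(Z)-3-hydroxyprop-1-enyl]-7-methoxy-2-(3-methoxy-4-triisopropylsilyloxyphenyl)-2,3-dihydrobenzofuran-3-yl]methyl 4-hydroxybenzoate | COc1cc([C@H]2Oc3c(OC)cc(/C=C\CO)cc3[C@@H]2COC(=O)c2ccc(O)cc2)ccc1O[Si](C(C)C)(C(C)C)C(C)C | intermediate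
16 | [(2S,3R)-7-methoxy-2-(3-methoxy-4-triisopropylsilyloxyphenyl)-5-[(Z)-3-oxoprop-1-enyl]-2,3-dihydrobenzofuran-3-yl]methyl 4-hydroxybenzoate | COc1cc([C@H]2Oc3c(OC)cc(/C=C\C=O)cc3[C@@H]2COC(=O)c2ccc(O)cc2)ccc1O[Si](C(C)C)(C(C)C)C(C)C | intermediate
17 | [(2S,3R)-2-(4-hydroxy-3-methoxyphenyl)-7-methoxy-5-[(Z)-3-oxoprop-1-enyl]-2,3-dihydrobenzofuran-3-yl]methyl 4-hydroxybenzoate | COc1cc([C@H]2Oc3c(OC)cc(/C=C\C=O)cc3[C@@H]2COC(=O)c2ccc(O)cc2)ccc1O | target

**Total step count:** 11. **Longest linear sequence:** 10 steps (3 to 17 through steps 2 to 11).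

**Steps most likely to fail**

**1. Step 5.**
- β-Hydride elimination may outrun CO insertion and aromatise ring B.
- Carbonylation may begin at the phenol oxygen before the ring closes.
- Methanol may compete with the phenol as the nucleophile at C2.
- The hindered diaryl alkene may bind poorly to palladium saturated with CO.
- Facial selectivity may be poor, or control at C3 may leak through a cationic pathway.

The fallback uses known chemistry, sets out from 2 and 4, and comes back at 9.
- NaBH4 in MeOH reduces 4 to [3-methoxy-4-(triisopropylsilyloxy)phenyl]methanol F1.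
- Mitsunobu etherification of phenol 2 with F1 (PPh3, DIAD, THF) gives 5-bromo-1-iodo-3-methoxy-2-{[3-methoxy-4-(triisopropylsilyloxy)phenyl]methoxy}benzene F2.
- Iodide-selective palladium-catalysed coupling with methyl diazoacetate (Pd(PPh3)4, Ag2CO3, Et3N, toluene, rt) gives methyl 2-(5-bromo-3-methoxy-2-{[3-methoxy-4-(triisopropylsilyloxy)phenyl]methoxy}phenyl)-2-diazoacetate F3.
- Enantioselective intramolecular C–H insertion of the rhodium carbene into the benzylic OCH2 group follows. It uses Rh2(R-PTTL)4 (dirhodium tetrakis[N-phthaloyl-(R)-tert-leucinate]), or its antipode if that one delivers the 2S series, in toluene at −60 °C.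
- This insertion closes ring B through C2–C3 and gives the cis ester methyl (2S,3R)-5-bromo-7-methoxy-2-(3-methoxy-4-triisopropylsilyloxyphenyl)-2,3-dihydrobenzofuran-3-carboxylate F4.
- Brief treatment with DBU in CH2Cl2 epimerises C3 to the more stable trans ester 9.

The same base treatment would also funnel any C3 epimer formed in step 5 into 9.

**2. Step 9.** Hydrogen uptake may not stop at the alkene, and Z to E isomerisation may occur on the metal surface.

The fallback avoids both alkyne and hydrogenation, sets out from 12 and 13, and comes back at 15.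
- Hydroalumination of 13 with LiAlH4 in THF, then quenching of the cyclic vinylalanate with n-Bu3SnOTf, gives (Z)-3-(tributylstannyl)prop-2-en-1-ol F5.
- Stille coupling of F5 with bromide 12 (Pd(PPh3)4, CuI, LiCl, DMF, 80 °C) transfers the alkenyl group with retention of geometry and gives 15 directly.

**3. Step 11.** The donor–acceptor enal may isomerise from Z to E through addition–elimination of fluoride or acetate, or through protonation. Release of the ring C phenoxide may open the C2–O1 bond through a para-quinone methide, with loss of configuration at C2.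

The fallback reverses the order of the last two operations so that the enal never meets fluoride. It sets out from 15 and comes back at 17.
- n-Bu4NF/AcOH in THF at 0 °C removes the silyl group at the alcohol stage. This gives [(2S,3R)-2-(4-hydroxy-3-methoxyphenyl)-5-[(Z)-3-hydroxyprop-1-enyl]-7-methoxy-2,3-dihydrobenzofuran-3-yl]methyl 4-hydroxybenzoate F6.
- Chemoselective allylic oxidation with activated MnO2 (CH2Cl2–EtOAc, dark) closes the synthesis at 17. This operation is known for free-phenolic coniferyl-alcohol-type side chains.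

**Further compounds**
F1 | step 5 | [3-methoxy-4-(triisopropylsilyloxy)phenyl]methanol | COc1cc(CO)ccc1O[Si](C(C)C)(C(C)C)C(C)C
F2 | step 5 | 5-bromo-1-iodo-3-methoxy-2-{[3-methoxy-4-(triisopropylsilyloxy)phenyl]methoxy}benzene | COc1cc(COc2c(I)cc(Br)cc2OC)ccc1O[Si](C(C)C)(C(C)C)C(C)C
F3 | step 5 | methyl 2-(5-bromo-3-methoxy-2-{[3-methoxy-4-(triisopropylsilyloxy)phenyl]methoxy}phenyl)-2-diazoacetate | COc1cc(COc2c(OC)cc(Br)cc2C(=[N+]=[N-])C(=O)OC)ccc1O[Si](C(C)C)(C(C)C)C(C)C
F4 | step 5 | methyl (2S,3R)-5-bromo-7-methoxy-2-(3-methoxy-4-triisopropylsilyloxyphenyl)-2,3-dihydrobenzofuran-3-carboxylate (cis) | COc1cc([C@H]2Oc3c(OC)cc(Br)cc3[C@H]2C(=O)OC)ccc1O[Si](C(C)C)(C(C)C)C(C)C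
F5 | step 9 | (Z)-3-(tributylstannyl)prop-2-en-1-ol | OC/C=C\[Sn](CCCC)(CCCC)CCCC
F6 | step 11 | [(2S,3R)-2-(4-hydroxy-3-methoxyphenyl)-5-[(Z)-3-hydroxyprop-1-enyl]-7-methoxy-2,3-dihydrobenzofuran-3-yl]methyl 4-hydroxybenzoate | COc1cc([C@H]2Oc3c(OC)cc(/C=C\CO)cc3[C@@H]2COC(=O)c2ccc(O)cc2)ccc1O
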